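A small charge of enzyme, 0.80 µM, meets 0.050 M of starting material in each flask, and I keep the books in percent of that charge.

the same everywhere: enzyme 0.80 µM
- north-east: starting material 0.050 M; second substrate 0.050 M; run made earlier
- east: starting material 0.050 M; second substrate 0.025 M; run made earlier
- south: starting material 0.050 M; second substrate 0.038 M; run made earlier
- winter: starting material 0.050 M (fed, over 15 h); second substrate 0.0500 M; all else is in the flask from the start; the feed brings no volume worth counting; time 25 h
- summer: starting material 0.050 M; second substrate 0.0500 M (fed, over 15 h); all else is in the flask from the start; the feed brings no volume worth counting; time 25 h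
- dawn: starting material 0.050 M; second substrate 0.0500 M; everything together at the start; time 25 h

- north-east (time / h: side product / %, target / %, starting material / %): 1.33: 0.6, 1.9, 97.2; 4.00: 4.0, 7.1, 91.4; 8.00: 6.7, 11.7, 82.8; 10.0: 10.6, 12.1, 75.6; 15.0: 17.2, 11.1, 71.6
- east (time / h: side product / %, target / %, starting material / %): 2.00: 2.0, 6.3, 93.8; 5.00: 4.1, 11.8, 86.6; 10.0: 11.7, 15.5, 74.3; 15.0: 20.9, 11.8, 68.9; 20.0: 27.0, 9.6, 62.3
- south (time / h: side product / %, target / %, starting material / %): 4.00: 3.1, 9.0, 89.2; 8.00: 8.6, 11.4, 80.6; 12.0: 14.5, 12.6, 73.2; 15.0: 20.2, 11.5, 69.0; 20.0: 26.8, 10.7, 63.5

(scatter of a reading: 1 percentage point)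

- percent here means starting material units held: one side product counts as two

1. the flask that comes out highest in amount of side product, in percent of the starting material charged; "all alike" if 1.5 percentage points covers them all (winter / summer / dawn / all alike)
2. amount of side product at the end, in percent of the starting material charged, winter
3. amount of side product at the end, in percent of the starting material charged, summer
4. amount of side product at the end, in percent of the starting material charged, dawn

Each percent stands in one of three entries: left, target or side product. The east run at 20.0 h sums to 98.9 %, so the books close within the scatter. One side product counts two, one unit of starting material and one of target, so target lost is half the side product gained. In the east run, between 10.0 h and 20.0 h, side product rises from 11.7 % to 27.0 %, while target averages 12.3 % and the fraction left averages 68.5 %. I carry one reading from this: H, the half-life of target against starting material standing at its full 0.050 M, which comes to 7.63 h. With a fraction a left, this loss of target is pseudo-first-order, and by this step alone target halves every H/a.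

Dawn repeats the north-east recipe. At 15.0 h that run reads 17.2 % side product, 11.1 % target and 71.6 % left, so H/a is 10.7 h. Holding those readings to the end, I reckon 31.6 % for dawn. Winter's feed has brought in, on average over its course, half the whole charge, and at that average level H/a is 15.3 h, longer than the figure for dawn. I expect winter lowest, with summer, whose starting material is all there from the start, close to dawn.

The forecast names summer as highest, with winter 17 % (12 % to 24 %), summer 32 % (27 % to 37 %) and dawn 30 % (26 % to 34 %); my dawn figure is higher than its. Its ground: “Target peaks near 12–15% and feeds the side product at about 0.12 × target per h, or as target squared.”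

The flasks give winter 12.2 %, summer 31.9 % and dawn 29.8 %, so summer is highest and each value lies in the forecast's range.

    second substrate + enzyme ⇌ complex B (K = 100 M⁻¹, k = 5.00 × 10⁵ M⁻¹ h⁻¹)
    complex A → enzyme + target (k = 4000 h⁻¹)
    starting material + target → side product (k = 1.70 M⁻¹ h⁻¹)
    complex B → enzyme + second product (k = 5100 h⁻¹)
    starting material + enzyme ⇌ complex A (K = 50.0 M⁻¹, k = 5.40 × 10⁶ M⁻¹ h⁻¹)
    enzyme → spent catalyst (k = 0.500 h⁻¹)

The neighbour is winter with its charge of starting material raised to 0.20 M. At the end of winter 83 % is left, so H/a gives target a half-life of 9.16 h. In the neighbour 83 % of the larger charge is left, and the same reckoning gives 2.31 h, shorter than winter's. The neighbour's books close at 82.6 % left, 1.03 % target and 16.3 % side product. Of all target made, winter still holds 41.8 % and the neighbour 11.2 %.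

(The readings come from a simulation on assumed constants, and the scatter is random.)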